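**Retrosynthetic overview**
1. Target 14 ⇒ amino-acetal 10: one acid cascade closes the pyrrolidine and oxazolidine rings (N,O-acetal), then ring B (aldol condensation of an aryl methyl ketone onto a masked 1,2-dione).
2. 10 ⇒ vinyl bromide 8 + 4-aminobutanal diethyl acetal 9 (vinylic substitution).
3. 8 ⇒ Cs-symmetric dibromo-p-quinol 4 + paeonol boronate 7: an enantiotopos-selective Suzuki coupling breaks the mirror plane, sets C4 and joins rings A and C.
4. 4 ⇒ 4-methylsyringol 1 (singlet-oxygen dearomatisation, then bromination); 7 ⇒ paeonol 5 (C–H borylation).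
5. Ring order: A (dearomatised arene) and C (paeonol) are bought; pyrrolidine and oxazolidine form next; ring B closes last.

Assumption 1: the compound is taken as the drawn 9-keto/10-CH2 tautomer (the form in the SMILES); prototropic equilibration after ring-B closure is assumed to converge on it.
Assumption 2: the sense of induction in step 4 cannot be predicted, so the ligand antipode that gives (R)-8 is chosen by experiment (both antipodes are available) and the configuration is confirmed on 8.
Numbering note: in the "Why" lines, C1–C10a are the phenanthrene locants of 14 (C1 ketone, C2 OMe, C3 N, C4 carbinol carbon, C4a/C10a ring fusion, C9 ketone, C10 CH2).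

**Step 1**
Reactants: 1 2,6-dimethoxy-4-methylphenol (4-methylsyringol)
Product: 3 4-hydroxy-2,6-dimethoxy-4-methylcyclohexa-2,5-dien-1-one, via hydroperoxide 2 (not isolated)
Conditions: O2 (1 atm), rose bengal (1 mol %), green LEDs, MeOH/aq. NaHCO3, 0 °C; then Me2S
Reagents that add atoms: dioxygen, O=O
Why: Photooxygenative dearomatisation, in which singlet oxygen adds across C1/C4 of the electron-rich p-alkylphenol (para-selective, whereas iodine(III) oxidants tend to attack the methoxy-bearing ortho carbon) and Me2S reduces the hydroperoxide; the product is Cs-symmetric, so no stereocentre is set.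

**Step 2**
Reactants: 3 4-hydroxy-2,6-dimethoxy-4-methylcyclohexa-2,5-dien-1-one
Product: 4 3,5-dibromo-4-hydroxy-2,6-dimethoxy-4-methylcyclohexa-2,5-dien-1-one
Conditions: Br2 (2.2 equiv), NaOAc, AcOH, rt
Reagents that add atoms: bromine, BrBr
Why: C3 and C5 are the β-carbons of the two methyl enol ethers, so buffered electrophilic bromination (addition–elimination, as in the bromination of 2,6-dimethoxybenzoquinone) gives the bis(β-bromo-α-methoxy-enone) with the mirror plane intact.

**Step 3**
Reactants: 5 paeonol, 1-(2-hydroxy-4-methoxyphenyl)ethan-1-one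
Product: 7 1-[2-hydroxy-4-methoxy-6-(4,4,5,5-tetramethyl-1,3,2-dioxaborolan-2-yl)phenyl]ethan-1-one, via bis-borylated ketone 6 (not isolated)
Conditions: B2pin2 (2.2 equiv), [Ir(OMe)(cod)]2 (1.5 mol %), AsPh3 (6 mol %), octane, 120 °C; then MeOH
Reagents that add atoms: bis(pinacolato)diboron, CC1(C)OB(OC1(C)C)B1OC(C)(C)C(C)(C)O1
Why: Ketone-directed iridium-catalysed ortho C–H borylation, in which the phenol is masked in situ as its O–Bpin ester, the carbonyl delivers iridium to the only C–H ortho to the acetyl group, and methanolysis frees the phenol.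

**Step 4**
Reactants: 4 3,5-dibromo-4-hydroxy-2,6-dimethoxy-4-methylcyclohexa-2,5-dien-1-one (1.3 equiv); 7 paeonol 6'-boronate
Product: 8 (R)-3-(2-acetyl-3-hydroxy-5-methoxyphenyl)-5-bromo-4-hydroxy-2,6-dimethoxy-4-methylcyclohexa-2,5-dien-1-one
Conditions: Pd(OAc)2 (5 mol %), enantiopure sSPhos (10 mol %), K3PO4, toluene/H2O, 10 °C→rt
Reagents that add atoms: none
Why: Proposed new method: enantiotopos-selective Suzuki–Miyaura coupling, in which irreversible oxidative addition of the chiral Pd(0)–monophosphine into one of the two enantiotopic C–Br bonds flanking the carbinol carbon sets C4 as R (the ligand sulfonate can hydrogen-bond the tertiary OH, and over-coupling preferentially removes the minor enantiomer); the closest known reaction type is the enantioselective desymmetrising Suzuki coupling of prochiral cyclic bis(alkenyl triflates) and of bis(aryl bromides) with chiral monophosphine–Pd catalysts.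

**Step 5**
Reactants: 8 (R)-bromo biaryl quinol; 9 4,4-diethoxybutan-1-amine (4-aminobutanal diethyl acetal)
Product: 10 (R)-3-(2-acetyl-3-hydroxy-5-methoxyphenyl)-5-[(4,4-diethoxybutyl)amino]-4-hydroxy-2,6-dimethoxy-4-methylcyclohexa-2,5-dien-1-one
Conditions: 9 (1.2 equiv), NaHCO3, MeCN, 40 °C
Reagents that add atoms: none
Why: Nucleophilic vinylic substitution (addition–elimination) of the vinylogous acyl bromide by the primary amine at the only halogen-bearing β-carbon gives the vinylogous amide and leaves C4 untouched.

**Step 6**
Reactants: 10 (R)-amino-acetal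
Product: 14 target CNP0528850.1 (C4 R; aminal carbon S), via aldehyde 11 (not isolated), via N,O-acetal 12 (not isolated), via diosphenol 13 (not isolated)
Conditions: 1 M aq. HCl/THF (1:3), 0 °C→rt; then 50 °C
Reagents that add atoms: none
Why: Acid unmasks the aldehyde, N-acyliminium-type N,O-acetalisation with the C4 hydroxyl closes the pyrrolidine and oxazolidine rings under thermodynamic control (pyrrolidine anti to the C4 methyl, which gives the S aminal carbon), and hydrolysis of the remaining methyl enol ether at C10a (the C2 enol ether is protected as part of the enaminone) then unveils a 1,2-dione carbonyl that undergoes intramolecular aldol condensation with the acetyl group and tautomerises to ring B.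

**Compound list**
1 | 2,6-dimethoxy-4-methylphenol (4-methylsyringol) | COc1cc(C)cc(OC)c1O | starting material
2 | 4-hydroperoxy-2,6-dimethoxy-4-methylcyclohexa-2,5-dien-1-one | COC1=CC(C)(OO)C=C(OC)C1=O | intermediate
3 | 4-hydroxy-2,6-dimethoxy-4-methylcyclohexa-2,5-dien-1-one | COC1=CC(C)(O)C=C(OC)C1=O | intermediate
4 | 3,5-dibromo-4-hydroxy-2,6-dimethoxy-4-methylcyclohexa-2,5-dien-1-one (Cs-symmetric, prochiral at C4) | COC1=C(Br)C(C)(O)C(Br)=C(OC)C1=O | intermediate
5 | paeonol, 1-(2-hydroxy-4-methoxyphenyl)ethan-1-one | CC(=O)c1ccc(OC)cc1O | starting material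
6 | 1-{4-methoxy-2-(pinacolboryl)-6-[(pinacolboryl)oxy]phenyl}ethan-1-one | CC(=O)c1c(OB2OC(C)(C)C(C)(C)O2)cc(OC)cc1B1OC(C)(C)C(C)(C)O1 | intermediate
7 | 1-[2-hydroxy-4-methoxy-6-(4,4,5,5-tetramethyl-1,3,2-dioxaborolan-2-yl)phenyl]ethan-1-one | CC(=O)c1c(O)cc(OC)cc1B1OC(C)(C)C(C)(C)O1 | intermediate
8 | (R)-3-(2-acetyl-3-hydroxy-5-methoxyphenyl)-5-bromo-4-hydroxy-2,6-dimethoxy-4-methylcyclohexa-2,5-dien-1-one | COC1=C(Br)[C@@](O)(C)C(c2cc(OC)cc(O)c2C(C)=O)=C(OC)C1=O | intermediate
9 | 4,4-diethoxybutan-1-amine (4-aminobutanal diethyl acetal) | NCCCC(OCC)OCC | starting material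
10 | (R)-3-(2-acetyl-3-hydroxy-5-methoxyphenyl)-5-[(4,4-diethoxybutyl)amino]-4-hydroxy-2,6-dimethoxy-4-methylcyclohexa-2,5-dien-1-one | COC1=C(NCCCC(OCC)OCC)[C@@](O)(C)C(c2cc(OC)cc(O)c2C(C)=O)=C(OC)C1=O | intermediate
11 | aldehyde of 10: (R)-4-{[the dienone C5]amino}butanal, all else as in 10 | COC1=C(NCCCC=O)[C@@](O)(C)C(c2cc(OC)cc(O)c2C(C)=O)=C(OC)C1=O | intermediate
12 | N,O-acetal of 11: the aldehyde carbon bridges the enaminone N and the C4 oxygen (fused pyrrolidine and oxazolidine); carbinol carbon R, aminal carbon S (H cis to the C4 methyl); aryl and C10a OMe as in 10 | COC1=C2N3CCC[C@@H]3O[C@]2(C)C(c2cc(OC)cc(O)c2C(C)=O)=C(OC)C1=O | intermediate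
13 | diosphenol of 12: the OMe next to the aryl-bearing carbon is replaced by OH (enol of the 1,2-dione); carbinol carbon R, aminal carbon S | COC1=C2N3CCC[C@@H]3O[C@]2(C)C(c2cc(OC)cc(O)c2C(C)=O)=C(O)C1=O | intermediate
14 | CNP0528850.1: 8-hydroxy-2,6-dimethoxy-4-methylphenanthrene-1,9(4H,10H)-dione whose C3 nitrogen and C4 oxygen are bridged by a pyrrolidin-2-yl aminal carbon (fused pyrrolo[2,1-b]oxazole); C4 R, aminal carbon S | COC1=C2N3CCC[C@@H]3O[C@]2(C)C2=C(CC(=O)c3c(O)cc(OC)cc32)C1=O | target

**Step count**
Total: 6 steps. Longest linear sequence: 5 steps (steps 1, 2, 4, 5, 6); step 3 is a one-step side branch.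

**Steps most likely to fail and their fallbacks**

Step 4 (desymmetrising Suzuki coupling) is the most exposed step. The enantioselectivity may be modest, the ortho-acetyl boronate is hindered, and the phenoxide of 7 could attack a β-bromoenone directly. The fallback moves the symmetry-breaking event to an organocatalytic annulation and sets out from 4. Acetal 9 is hydrolysed with aqueous HCl and basified to give 1-pyrroline F1. Quinol 4 and 1-pyrroline F1 are combined with a chiral phosphoric acid (TRIP type, 10 mol %) and Ag2CO3 as bromide scavenger in toluene at −20 °C. Hemiaminal formation at the quinol OH and enantiotopos-selective N-for-Br vinylic substitution should give bromo N,O-acetal F2, with both stereocentres set in one operation. An ordinary Suzuki coupling of bromo N,O-acetal F2 with 7 (Pd/SPhos, K3PO4) then returns to the route at 12, which is carried through the warm-acid stage of step 6 to 14.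

Step 6 (acid cascade) is the second risk. Once the enaminone is in place its carbonyl is protonated first, which may slow hydrolysis of the C10a enol ether, and the product is exposed to warm acid. The fallback changes the order of ring construction and sets out from 8. Aqueous TsOH in MeCN at 40 °C acts on 8 while ring A is still an ordinary dienone (enol-ether hydrolysis at the aryl-bearing arm, then aldol condensation) and gives tricyclic bromoquinol F3. Amination of tricyclic bromoquinol F3 with 9 (NaHCO3, MeCN) gives tricyclic amino-acetal F4. Brief treatment of tricyclic amino-acetal F4 with dilute acid at room temperature then closes only the N,O-acetal and returns to the route at 14.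

Step 3 (ketone-directed borylation) is the third risk. The O–Bpin group next to the acetyl group may chelate the carbonyl and weaken its directing ability. The fallback replaces the ketone by a stronger directing group and sets out from 5. Condensation with 1,1-dimethylhydrazine gives paeonol N,N-dimethylhydrazone F5. Hydrazone-directed iridium-catalysed ortho-borylation (B2pin2, then MeOH) gives borylated hydrazone F6. Mild hydrolysis of borylated hydrazone F6 (aqueous oxalic acid, THF) returns to the route at 7.

**Further compounds**
F1 | step 4 | 1-pyrroline (3,4-dihydro-2H-pyrrole) | C1CC=NC1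
F2 | step 4 | bromo N,O-acetal: 12 with Br in place of the aryl group (same spatial arrangement as 14; the carbinol carbon is S by CIP because Br outranks N; aminal carbon S) | COC1=C2N3CCC[C@@H]3O[C@]2(C)C(Br)=C(OC)C1=O
F3 | step 6 | (R)-3-bromo-4,8-dihydroxy-2,6-dimethoxy-4-methylphenanthrene-1,9(4H,10H)-dione | COC1=C(Br)[C@@](O)(C)C2=C(CC(=O)c3c(O)cc(OC)cc32)C1=O
F4 | step 6 | (R)-3-[(4,4-diethoxybutyl)amino]-4,8-dihydroxy-2,6-dimethoxy-4-methylphenanthrene-1,9(4H,10H)-dione | COC1=C(NCCCC(OCC)OCC)[C@@](O)(C)C2=C(CC(=O)c3c(O)cc(OC)cc32)C1=O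
F5 | step 3 | paeonol N,N-dimethylhydrazone | CC(=NN(C)C)c1ccc(OC)cc1O
F6 | step 3 | N,N-dimethylhydrazone of 7 | CC(=NN(C)C)c1c(O)cc(OC)cc1B1OC(C)(C)C(C)(C)O1
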